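**Plan**

Germacrane numbering is used for the ring compounds: ring C1–C10 with the C9 ketone, (E)-C1=C10 (methyl C14), 4,5-epoxide (C15 on C4), spiro 7,11-epoxide (C12 and C13 on C11).
Retrosynthesis: remove the two acetates and the C9 ketone (from a protected carbinol); open the 7,11-epoxide (Sharpless, C12–OH) and the 4,5-epoxide (Payne shift of a 4,15-epoxy-5-ol); cut the ring bond C4–C5; then cut C6–C7 (Negishi), the C9–O–C12 lactone, C8–C9 (aldol) and C1=C2 (Wittig).
Enabling feature: in the ten-membered ring C1–C10, C4 carries the one-carbon branch C15 and sits next to oxygenated C5. This 2-methylene carbinol pattern arises when a C5 aldehyde couples at the internal carbon of a terminal C4≡C15 alkyne.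
Forward: oxidation–Wittig builds C1–C4/C9/C10/C14; vinylogous aldol and lactonisation add C8, C7, C11–C13 (the lactone ring fixes C8 cis to C12); a triflate Negishi coupling adds C6–C5; lactone reduction, protection and aldehyde release give the ynal; nickel-catalysed reductive macrocyclisation closes the only carbocycle; oxidation levels and epoxides are then adjusted.
Stereochemistry: (E)-C1=C10 from the stabilised ylide; C7=C11 geometry from the lactone; C5 from CBS reduction; C4 from hydroxyl-directed epoxidation followed by Payne inversion; C7/C11 from Sharpless epoxidation with D-(−)-tartrate; C9 is a sacrificial carbinol (titanium–BINOL aldol) erased in the last step.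

Key step: step 11

Assumption: the (R)-BINOL titanium catalyst is taken to give the (9R) carbinol by analogy with aryl and alkenyl aldehydes; C9 ends as a ketone, so the opposite sense would change only the descriptors of intermediates.
Remark: the C7 descriptor is R in 24–26 and S in 27 for the same geometry, because oxidation at C9 reverses the CIP ranking of C8 and C6.

**Route**

Step 1
Reactants: 1 pent-4-yn-1-ol; 2 2-(triphenylphosphoranylidene)propanal
Product: 4 (2E)-2-methylhept-2-en-6-ynal, via pent-4-ynal 3 (not isolated)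
Conditions: TEMPO (10 mol %), PhI(OAc)2, CH2Cl2, rt; then 2, 40 °C
Reagents that add atoms: none
Why: The nitroxyl-catalysed oxidation should stop at the aldehyde, and the formyl-stabilised ylide should then give the (E)-trisubstituted enal under thermodynamic control (one-flask oxidation–Wittig olefination), so the volatile aldehyde 3 need not be isolated.

Step 2
Reactants: 5 ethyl 2-methyl-3-oxobutanoate
Product: 6 1-ethoxy-2-methyl-1,3-bis(trimethylsilyloxy)buta-1,3-diene
Conditions: LiN(iPr)2 (2.2 equiv), THF, −78 to 0 °C; Me3SiCl, −78 °C to rt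
Reagents that add atoms: chlorotrimethylsilane, C[Si](C)(C)Cl
Why: Double deprotonation of the β-keto ester (α-CH, then the γ-methyl) and O-silylation of both enolate oxygens should give the bis(silyl) dienol ether, whose ketene acetal geometry is irrelevant (dienolate formation and silyl enol ether synthesis).

Step 3
Reactants: 4 (2E)-2-methylhept-2-en-6-ynal; 6 1-ethoxy-2-methyl-1,3-bis(trimethylsilyloxy)buta-1,3-diene
Product: 8 ethyl (5R,6E)-5-hydroxy-2,6-dimethyl-3-oxoundec-6-en-10-ynoate, via bis-silyl aldol adduct 7 (not isolated)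
Conditions: Ti(OiPr)4 (10 mol %), (R)-BINOL (10 mol %), 4 Å MS, THF, −78 °C to rt; then CF3CO2H, THF/H2O, 0 °C
Reagents that add atoms: none
Why: In this catalytic asymmetric vinylogous Mukaiyama aldol addition the titanium–BINOL Lewis acid should activate the aldehyde for 1,2-attack by the terminal (γ) carbon of the dienol ether, the ligand shielding one carbonyl face to set the carbinol centre (future C9, expected R), and acid then removes both silyl groups; the terminal alkyne is inert and the C2 epimers are of no consequence.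

Step 4
Reactants: 8 ethyl (5R,6E)-5-hydroxy-2,6-dimethyl-3-oxoundec-6-en-10-ynoate
Product: 9 (6R)-6-[(2E)-hept-2-en-6-yn-2-yl]-4-hydroxy-3-methyl-5,6-dihydro-2H-pyran-2-one
Conditions: K2CO3, MeOH, rt; then HCl (aq) to pH 2
Reagents that add atoms: none
Why: Intramolecular transesterification (lactonisation) of the δ-hydroxy β-keto ester should close the six-membered lactone, driven by formation of the stabilised vinylogous carboxylate, with no bond to the carbinol stereocentre broken.

Step 5
Reactants: 9 (6R)-6-[(2E)-hept-2-en-6-yn-2-yl]-4-hydroxy-3-methyl-5,6-dihydro-2H-pyran-2-one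
Product: 10 (6R)-6-[(2E)-hept-2-en-6-yn-2-yl]-3-methyl-2-oxo-5,6-dihydro-2H-pyran-4-yl trifluoromethanesulfonate
Conditions: Tf2O, Et3N, CH2Cl2, −78 °C
Reagents that add atoms: trifluoromethanesulfonic anhydride, O=S(=O)(OS(=O)(=O)C(F)(F)F)C(F)(F)F
Why: O-Sulfonylation of the vinylogous acid (enol triflate formation) should give the conjugated 4-triflyloxy lactone, in which the ring holds the future C8 and C12 cis on the future C7=C11 alkene.

Step 6
Reactants: 10 (6R)-6-[(2E)-hept-2-en-6-yn-2-yl]-3-methyl-2-oxo-5,6-dihydro-2H-pyran-4-yl trifluoromethanesulfonate; 11 (1,3-dioxolan-2-ylmethyl)zinc bromide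
Product: 12 (6R)-4-(1,3-dioxolan-2-ylmethyl)-6-[(2E)-hept-2-en-6-yn-2-yl]-3-methyl-5,6-dihydro-2H-pyran-2-one
Conditions: Pd(PPh3)4 (5 mol %), THF, rt to 50 °C
Reagents that add atoms: none
Why: In this Negishi cross-coupling, zerovalent palladium should insert into the activated vinylogous C–OTf bond and the alkylzinc should transmetalate and couple with retention of alkene geometry, introducing C6 and C5 (as the acetal); the weakly basic zinc reagent should leave the lactone and the terminal alkyne untouched.

Step 7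
Reactants: 12 (6R)-4-(1,3-dioxolan-2-ylmethyl)-6-[(2E)-hept-2-en-6-yn-2-yl]-3-methyl-5,6-dihydro-2H-pyran-2-one
Product: 13 (2E,5R,6E)-3-(1,3-dioxolan-2-ylmethyl)-2,6-dimethylundeca-2,6-dien-10-yne-1,5-diol
Conditions: iBu2AlH (4.5 equiv), CH2Cl2, −78 °C to rt; potassium sodium tartrate (aq)
Reagents that add atoms: none
Why: Hydride 1,2-reduction of the unsaturated lactone through the lactol should give the ene-diol with the tetrasubstituted alkene geometry unchanged (C1 cis to C4), the acetal and alkyne being inert at this temperature.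

Step 8
Reactants: 13 (2E,5R,6E)-3-(1,3-dioxolan-2-ylmethyl)-2,6-dimethylundeca-2,6-dien-10-yne-1,5-diol
Product: 14 (2E,5R,6E)-1-(tert-butyldimethylsilyloxy)-3-(1,3-dioxolan-2-ylmethyl)-2,6-dimethylundeca-2,6-dien-10-yn-5-ol
Conditions: TBSCl (1.05 equiv), imidazole, CH2Cl2, −20 to 0 °C
Reagents that add atoms: tert-butyldimethylsilyl chloride, CC(C)(C)[Si](C)(C)Cl
Why: Silylation should take place at the primary allylic hydroxyl much faster than at the hindered secondary one (selective silyl ether formation).

Step 9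
Reactants: 14 (2E,5R,6E)-1-(tert-butyldimethylsilyloxy)-3-(1,3-dioxolan-2-ylmethyl)-2,6-dimethylundeca-2,6-dien-10-yn-5-ol
Product: 15 tert-butyl{[(2E,5R,6E)-3-(1,3-dioxolan-2-ylmethyl)-5-(4-methoxybenzyloxy)-2,6-dimethylundeca-2,6-dien-10-yn-1-yl]oxy}dimethylsilane
Conditions: NaH (1.1 equiv), 4-MeOC6H4CH2Cl, Bu4NI (cat.), THF/DMF, 0 °C to rt
Reagents that add atoms: 4-methoxybenzyl chloride, COc1ccc(CCl)cc1
Why: In this Williamson etherification the alkoxide forms in strong preference to the acetylide with one equivalent of base and is benzylated, giving a C9 ether that is orthogonal to the silyl ethers and removable under neutral oxidative conditions.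

Step 10
Reactants: 15 tert-butyl{[(2E,5R,6E)-3-(1,3-dioxolan-2-ylmethyl)-5-(4-methoxybenzyloxy)-2,6-dimethylundeca-2,6-dien-10-yn-1-yl]oxy}dimethylsilane
Product: 16 (3E,5R,6E)-3-[1-(tert-butyldimethylsilyloxy)propan-2-ylidene]-5-(4-methoxybenzyloxy)-6-methylundec-6-en-10-ynal
Conditions: Et3SiOTf, 2,4,6-collidine, CH2Cl2, 0 °C; then H2O; used crude
Reagents that add atoms: water, O
Why: Silyl triflate/collidine acetal cleavage should convert the aldehyde acetal into a collidinium salt that water hydrolyses without free acid, so the silyl and benzyl ethers survive and the β,γ-unsaturated aldehyde is not drawn into conjugation.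

Step 11
Reactants: 16 (3E,5R,6E)-3-[1-(tert-butyldimethylsilyloxy)propan-2-ylidene]-5-(4-methoxybenzyloxy)-6-methylundec-6-en-10-ynal
Product: 17 (1(10)E,9R)-12-(tert-butyldimethylsilyloxy)-9-(4-methoxybenzyloxy)-5-(triethylsilyloxy)germacra-1(10),4(15),7(11)-triene (C12 cis to C8; both C5 epimers)
Conditions: Ni(cod)2 (30 mol %), 1,3-bis(2,6-diisopropylphenyl)-4,5-diphenylimidazolinium tetrafluoroborate (30 mol %), KOtBu (30 mol %), Et3SiH (5 equiv), THF, rt, syringe-pump addition of 16 over 8 h (final 2 mM)
Reagents that add atoms: triethylsilane, CC[SiH](CC)CC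
Why: Oxidative cyclisation of the alkyne and the aldehyde on zerovalent nickel should give an oxanickelacyclopentene in which the bulky carbene forces the small alkyne terminus (C15–H) next to nickel, so the new C–C bond joins C5 to the internal carbon C4; σ-bond metathesis with Et3SiH then puts silicon on oxygen, and C–H reductive elimination at C15 releases the silyl ether and the catalyst. The closest known reaction type is the nickel–N-heterocyclic carbene reductive macrocyclisation of terminal ynals with ligand-controlled exocyclic-methylene regiochemistry, established for rings of twelve and more members, so the ten-membered case lies at the lower limit. The ten-membered ring closes in exo mode at the alkyne (only C4 enters the ring, C15 stays outside as the methylene) and exo at the carbonyl (oxygen outside the ring). The one new stereocentre, C5, is not controlled (only the remote C9 centre could bias it), and both epimers converge on enone 19. The step needs exo over endo regioselectivity, which the large ligand and the unhindered terminal alkyne should secure, and ring closure over oligomerisation, which slow addition at high dilution and the two rigid alkenes (E-C1=C10 and the tetrasubstituted C7=C11) should favour; the substrate carries no other nickel-reactive group (no enone, allylic ester or epoxide).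

Step 12
Reactants: 17 (1(10)E,9R)-12-(tert-butyldimethylsilyloxy)-9-(4-methoxybenzyloxy)-5-(triethylsilyloxy)germacra-1(10),4(15),7(11)-triene
Product: 19 (1(10)E,9R)-12-(tert-butyldimethylsilyloxy)-9-(4-methoxybenzyloxy)germacra-1(10),4(15),7(11)-trien-5-one, via C5 alcohols 18 (not isolated)
Conditions: IBX (3 equiv), DMSO, rt
Reagents that add atoms: none
Why: IBX in DMSO should cleave the triethylsilyl ether while leaving the tert-butyldimethylsilyl ether intact and then oxidise the liberated allylic alcohol (hypervalent iodine oxidation), so both C5 epimers converge on one α-methylene ketone under non-basic conditions that should not move the C7=C11 alkene.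

Step 13
Reactants: 19 (1(10)E,9R)-12-(tert-butyldimethylsilyloxy)-9-(4-methoxybenzyloxy)germacra-1(10),4(15),7(11)-trien-5-one
Product: 20 (1(10)E,5R,9R)-12-(tert-butyldimethylsilyloxy)-9-(4-methoxybenzyloxy)germacra-1(10),4(15),7(11)-trien-5-ol
Conditions: (S)-2-methyl-CBS-oxazaborolidine (0.5 equiv), catecholborane (1.5 equiv), toluene, −78 °C
Reagents that add atoms: none
Why: In the Corey–Bakshi–Shibata reduction the catalyst–borane complex should bind the carbonyl with the α-methylene vinyl group (C4 side) as the large substituent and the C6 methylene as the small one, so the (S)-catalyst delivers hydride to the face that gives (5R), and catecholborane at low temperature ensures 1,2-reduction without hydroboration.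

Step 14
Reactants: 20 (1(10)E,5R,9R)-12-(tert-butyldimethylsilyloxy)-9-(4-methoxybenzyloxy)germacra-1(10),4(15),7(11)-trien-5-ol
Product: 21 (1(10)E,4S,5R,9R)-4,15-epoxy-12-(tert-butyldimethylsilyloxy)-9-(4-methoxybenzyloxy)germacra-1(10),7(11)-dien-5-ol
Conditions: VO(acac)2 (5 mol %), t-BuOOH (1.2 equiv, decane), CH2Cl2, 0 °C
Reagents that add atoms: tert-butyl hydroperoxide, CC(C)(C)OO
Why: In this vanadium-catalysed hydroxyl-directed epoxidation the vanadate ester of the C5 alcohol should deliver oxygen to C4=C15 through the conformer that minimises A(1,2) strain (C5–H near C3, C6 turned away), which gives the (4S,5R) epoxy alcohol (erythro in acyclic models); the ether-flanked C1=C10 alkene should not react and the homoallylic C7=C11 alkene reacts more slowly, so the oxidant is held to a slight excess.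

Step 15
Reactants: 21 (1(10)E,4S,5R,9R)-4,15-epoxy-12-(tert-butyldimethylsilyloxy)-9-(4-methoxybenzyloxy)germacra-1(10),7(11)-dien-5-ol
Product: 22 (1(10)E,4R,5R,9R)-4,5-epoxy-12-(tert-butyldimethylsilyloxy)-9-(4-methoxybenzyloxy)germacra-1(10),7(11)-dien-15-ol
Conditions: NaOH (0.5 M aq), t-BuOH, rt
Reagents that add atoms: none
Why: In the Payne rearrangement the C5 alkoxide should open the 4,15-epoxide at C4 from the rear (inversion at C4, retention at C5), giving the 4,5-epoxide with ring bonds C3 and C6 cis, and the equilibrium should favour the trisubstituted epoxide with the primary alkoxide.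

Step 16
Reactants: 22 (1(10)E,4R,5R,9R)-4,5-epoxy-12-(tert-butyldimethylsilyloxy)-9-(4-methoxybenzyloxy)germacra-1(10),7(11)-dien-15-ol
Product: 23 (1(10)E,4R,5R,9R)-4,5-epoxy-9-(4-methoxybenzyloxy)germacra-1(10),7(11)-diene-12,15-diol
Conditions: Bu4NF, THF, 0 °C
Reagents that add atoms: none
Why: Fluoride-mediated desilylation should free the primary C12 allylic alcohol while the benzyl ether and the epoxide (already on the favoured side of the Payne equilibrium) are unaffected.

Step 17
Reactants: 23 (1(10)E,4R,5R,9R)-4,5-epoxy-9-(4-methoxybenzyloxy)germacra-1(10),7(11)-diene-12,15-diol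
Product: 24 (1(10)E,4R,5R,7R,9R,11R)-4,5:7,11-diepoxy-9-(4-methoxybenzyloxy)germacr-1(10)-ene-12,15-diol
Conditions: Ti(OiPr)4 (20 mol %), D-(−)-diisopropyl tartrate (24 mol %), t-BuOOH, 4 Å MS, CH2Cl2, −20 °C
Reagents that add atoms: tert-butyl hydroperoxide, CC(C)(C)OO
Why: In the Sharpless asymmetric epoxidation the C12 allylic alcohol binds the titanium–tartrate complex, and D-(−)-tartrate should deliver oxygen to the face that gives (11R) and, by syn addition to the fixed alkene geometry (C8 cis to C12), the C7 configuration of the target; the C15 epoxy alcohol has no alkene within reach and C1=C10 is flanked only by an ether.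

Step 18
Reactants: 24 (1(10)E,4R,5R,7R,9R,11R)-4,5:7,11-diepoxy-9-(4-methoxybenzyloxy)germacr-1(10)-ene-12,15-diol
Product: 25 (1(10)E,4R,5R,7R,9R,11R)-12,15-diacetoxy-4,5:7,11-diepoxy-9-(4-methoxybenzyloxy)germacr-1(10)-ene
Conditions: Ac2O, pyridine, DMAP (cat.), CH2Cl2, 0 °C
Reagents that add atoms: acetic anhydride, CC(=O)OC(C)=O
Why: Acylation of both primary alcohols should be clean, and it is done before C9 becomes a ketone so that no β,γ-epoxy ketone is exposed to base (esterification).

Step 19
Reactants: 25 (1(10)E,4R,5R,7R,9R,11R)-12,15-diacetoxy-4,5:7,11-diepoxy-9-(4-methoxybenzyloxy)germacr-1(10)-ene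
Product: 26 (1(10)E,4R,5R,7R,9R,11R)-12,15-diacetoxy-4,5:7,11-diepoxygermacr-1(10)-en-9-ol
Conditions: DDQ, CH2Cl2/pH 7 phosphate buffer, 0 °C to rt
Reagents that add atoms: none
Why: Oxidative cleavage of the 4-methoxybenzyl ether (hydride abstraction by the quinone, hydrolysis of the oxocarbenium ion) should proceed under buffered neutral conditions that spare both epoxides and both acetates.

Step 20
Reactants: 26 (1(10)E,4R,5R,7R,9R,11R)-12,15-diacetoxy-4,5:7,11-diepoxygermacr-1(10)-en-9-ol
Product: 27 (1(10)E,4R,5R,7S,11R)-12,15-diacetoxy-4,5:7,11-diepoxygermacr-1(10)-en-9-one (target)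
Conditions: Dess–Martin periodinane, pyridine, CH2Cl2, 0 °C to rt
Reagents that add atoms: none
Why: Dess–Martin oxidation of the secondary allylic alcohol should give the (E)-enone under near-neutral conditions, placed last so that the base-sensitive β,γ-epoxy ketone is never carried through another step.

**Compound list**

1 | pent-4-yn-1-ol | C#CCCCO | starting material
2 | 2-(triphenylphosphoranylidene)propanal | CC(C=O)=P(c1ccccc1)(c1ccccc1)c1ccccc1 | starting material
3 | pent-4-ynal | C#CCCC=O | intermediate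
4 | (2E)-2-methylhept-2-en-6-ynal | C#CCC/C=C(\C)C=O | intermediate
5 | ethyl 2-methyl-3-oxobutanoate (ethyl 2-methylacetoacetate) | CCOC(=O)C(C)C(C)=O | starting material
6 | 1-ethoxy-2-methyl-1,3-bis(trimethylsilyloxy)buta-1,3-diene (ketene acetal geometry not defined) | C=C(O[Si](C)(C)C)C(C)=C(OCC)O[Si](C)(C)C | intermediate
7 | (5R,6E)-1-ethoxy-2,6-dimethyl-1,5-bis(trimethylsilyloxy)undeca-1,6-dien-10-yn-3-one (bis-silyl aldol adduct) | CCOC(O[Si](C)(C)C)=C(C)C(=O)C[C@@H](O[Si](C)(C)C)/C(C)=C/CCC#C | intermediate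
8 | ethyl (5R,6E)-5-hydroxy-2,6-dimethyl-3-oxoundec-6-en-10-ynoate (C2 epimers) | CCOC(=O)C(C)C(=O)C[C@@H](O)/C(C)=C/CCC#C | intermediate
9 | (6R)-6-[(2E)-hept-2-en-6-yn-2-yl]-4-hydroxy-3-methyl-5,6-dihydro-2H-pyran-2-one | CC1=C(O)C[C@H](/C(C)=C/CCC#C)OC1=O | intermediate
10 | (6R)-6-[(2E)-hept-2-en-6-yn-2-yl]-3-methyl-2-oxo-5,6-dihydro-2H-pyran-4-yl trifluoromethanesulfonate | CC1=C(OS(=O)(=O)C(F)(F)F)C[C@H](/C(C)=C/CCC#C)OC1=O | intermediate
11 | (1,3-dioxolan-2-ylmethyl)zinc bromide | Br[Zn]CC1OCCO1 | starting material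
12 | (6R)-4-(1,3-dioxolan-2-ylmethyl)-6-[(2E)-hept-2-en-6-yn-2-yl]-3-methyl-5,6-dihydro-2H-pyran-2-one | CC1=C(CC2OCCO2)C[C@H](/C(C)=C/CCC#C)OC1=O | intermediate
13 | (2E,5R,6E)-3-(1,3-dioxolan-2-ylmethyl)-2,6-dimethylundeca-2,6-dien-10-yne-1,5-diol (C1 cis to C4) | OC/C(C)=C(/CC1OCCO1)C[C@@H](O)/C(C)=C/CCC#C | intermediate
14 | (2E,5R,6E)-1-(tert-butyldimethylsilyloxy)-3-(1,3-dioxolan-2-ylmethyl)-2,6-dimethylundeca-2,6-dien-10-yn-5-ol | CC(C)(C)[Si](C)(C)OC/C(C)=C(/CC1OCCO1)C[C@@H](O)/C(C)=C/CCC#C | intermediate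
15 | tert-butyl{[(2E,5R,6E)-3-(1,3-dioxolan-2-ylmethyl)-5-(4-methoxybenzyloxy)-2,6-dimethylundeca-2,6-dien-10-yn-1-yl]oxy}dimethylsilane | CC(C)(C)[Si](C)(C)OC/C(C)=C(/CC1OCCO1)C[C@@H](OCc1ccc(OC)cc1)/C(C)=C/CCC#C | intermediate
16 | (3E,5R,6E)-3-[1-(tert-butyldimethylsilyloxy)propan-2-ylidene]-5-(4-methoxybenzyloxy)-6-methylundec-6-en-10-ynal (ynal precursor of the key step) | O=CC/C(=C(\C)CO[Si](C)(C)C(C)(C)C)C[C@@H](OCc1ccc(OC)cc1)/C(C)=C/CCC#C | intermediate
17 | (1(10)E,9R)-12-(tert-butyldimethylsilyloxy)-9-(4-methoxybenzyloxy)-5-(triethylsilyloxy)germacra-1(10),4(15),7(11)-triene (C12 cis to C8; both C5 epimers) | C=C1CC/C=C(\C)[C@H](OCc2ccc(OC)cc2)C/C(=C(/C)CO[Si](C)(C)C(C)(C)C)CC1O[Si](CC)(CC)CC | intermediate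
18 | (1(10)E,9R)-12-(tert-butyldimethylsilyloxy)-9-(4-methoxybenzyloxy)germacra-1(10),4(15),7(11)-trien-5-ol (both C5 epimers) | C=C1CC/C=C(\C)[C@H](OCc2ccc(OC)cc2)C/C(=C(/C)CO[Si](C)(C)C(C)(C)C)CC1O | intermediate
19 | (1(10)E,9R)-12-(tert-butyldimethylsilyloxy)-9-(4-methoxybenzyloxy)germacra-1(10),4(15),7(11)-trien-5-one | C=C1CC/C=C(\C)[C@H](OCc2ccc(OC)cc2)C/C(=C(/C)CO[Si](C)(C)C(C)(C)C)CC1=O | intermediate
20 | (1(10)E,5R,9R)-12-(tert-butyldimethylsilyloxy)-9-(4-methoxybenzyloxy)germacra-1(10),4(15),7(11)-trien-5-ol | C=C1CC/C=C(\C)[C@H](OCc2ccc(OC)cc2)C/C(=C(/C)CO[Si](C)(C)C(C)(C)C)C[C@H]1O | intermediate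
21 | (1(10)E,4S,5R,9R)-4,15-epoxy-12-(tert-butyldimethylsilyloxy)-9-(4-methoxybenzyloxy)germacra-1(10),7(11)-dien-5-ol | O1C[C@]12CC/C=C(\C)[C@H](OCc3ccc(OC)cc3)C/C(=C(/C)CO[Si](C)(C)C(C)(C)C)C[C@H]2O | intermediate
22 | (1(10)E,4R,5R,9R)-4,5-epoxy-12-(tert-butyldimethylsilyloxy)-9-(4-methoxybenzyloxy)germacra-1(10),7(11)-dien-15-ol | OC[C@]12CC/C=C(\C)[C@H](OCc3ccc(OC)cc3)C/C(=C(/C)CO[Si](C)(C)C(C)(C)C)C[C@H]1O2 | intermediate
23 | (1(10)E,4R,5R,9R)-4,5-epoxy-9-(4-methoxybenzyloxy)germacra-1(10),7(11)-diene-12,15-diol | OC[C@]12CC/C=C(\C)[C@H](OCc3ccc(OC)cc3)C/C(=C(/C)CO)C[C@H]1O2 | intermediate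
24 | (1(10)E,4R,5R,7R,9R,11R)-4,5:7,11-diepoxy-9-(4-methoxybenzyloxy)germacr-1(10)-ene-12,15-diol | OC[C@]12CC/C=C(\C)[C@H](OCc4ccc(OC)cc4)C[C@]3(C[C@H]1O2)O[C@]3(C)CO | intermediate
25 | (1(10)E,4R,5R,7R,9R,11R)-12,15-diacetoxy-4,5:7,11-diepoxy-9-(4-methoxybenzyloxy)germacr-1(10)-ene | CC(=O)OC[C@]12CC/C=C(\C)[C@H](OCc4ccc(OC)cc4)C[C@]3(C[C@H]1O2)O[C@]3(C)COC(C)=O | intermediate
26 | (1(10)E,4R,5R,7R,9R,11R)-12,15-diacetoxy-4,5:7,11-diepoxygermacr-1(10)-en-9-ol | CC(=O)OC[C@]12CC/C=C(\C)[C@H](O)C[C@]3(C[C@H]1O2)O[C@]3(C)COC(C)=O | intermediate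
27 | (1(10)E,4R,5R,7S,11R)-12,15-diacetoxy-4,5:7,11-diepoxygermacr-1(10)-en-9-one, CNP0185847.3 | CC(=O)OC[C@]12CC/C=C(\C)C(=O)C[C@]3(C[C@H]1O2)O[C@]3(C)COC(C)=O | target

**Step count and risks**

Total: 20 steps. Longest linear sequence: 19 steps (from 1 through steps 1 and 3–20; step 2 is the one-step branch to 6).

Steps most likely to fail:

1. Step 11 (macrocyclisation). Closure of the ten-membered ring is slow, so intermolecular coupling to oligomers, bond formation at the terminal alkyne carbon (endo closure) or simple hydrosilylation of the aldehyde or alkyne may outrun it. The fallback forms the same C4–C5 bond by a stoichiometric vinyl-metal addition. It sets out from 15: nickel-catalysed Markovnikov hydroalumination (iBu2AlH, Ni(dppp)Cl2, THF) followed by N-iodosuccinimide should give the 2-iodo-1-alkene acetal tert-butyl{[(2E,5R,6E)-3-(1,3-dioxolan-2-ylmethyl)-10-iodo-5-(4-methoxybenzyloxy)-2,6-dimethylundeca-2,6,10-trien-1-yl]oxy}dimethylsilane F1. The silyl triflate/collidine acetal cleavage of step 10 then gives the iodo aldehyde (3E,5R,6E)-3-[1-(tert-butyldimethylsilyloxy)propan-2-ylidene]-10-iodo-5-(4-methoxybenzyloxy)-6-methylundeca-6,10-dienal F2. A Nozaki–Hiyama–Kishi macrocyclisation (CrCl2, NiCl2 cat., DMSO/THF, high dilution) should deliver the C5 alcohols 18, which are oxidised with Dess–Martin periodinane; the fallback comes back to the route at 19.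

2. Step 14 (directed epoxidation). The ring conformation may override the A(1,2) preference and send oxygen to the wrong face of C4=C15, or the hydroxyl may direct oxidation to the homoallylic C7=C11 alkene. The fallback replaces the epoxidation/Payne pair by a transposition and a reagent-controlled epoxidation. It sets out from 20: acetylation (Ac2O, pyridine) gives the C5 acetate (1(10)E,5R,9R)-5-acetoxy-12-(tert-butyldimethylsilyloxy)-9-(4-methoxybenzyloxy)germacra-1(10),4(15),7(11)-triene F4. A PdCl2(MeCN)2-catalysed 1,3-acetate shift (chair-like [3,3] course, C6 cis to C3) should give the primary acetate (1(10)E,4E,9R)-15-acetoxy-12-(tert-butyldimethylsilyloxy)-9-(4-methoxybenzyloxy)germacra-1(10),4,7(11)-triene F5, with the C4=C5 alkene in the ring (ring bonds cis). Methanolysis (K2CO3, MeOH) gives the allylic alcohol (1(10)E,4E,9R)-12-(tert-butyldimethylsilyloxy)-9-(4-methoxybenzyloxy)germacra-1(10),4,7(11)-trien-15-ol F6. Sharpless epoxidation with D-(−)-diisopropyl tartrate then sets C4 and C5 together; the fallback comes back to the route at 22.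

3. Step 13 (CBS reduction). Inside the ring the two carbonyl substituents may be differentiated too weakly, so hydride delivery to both faces would erode the C5 configuration. The fallback separates the epimers by a matched oxidation instead of an asymmetric reduction. It sets out from 19: Luche reduction (NaBH4, CeCl3·7H2O, MeOH, −78 °C) gives 20 together with its epimer (1(10)E,5S,9R)-12-(tert-butyldimethylsilyloxy)-9-(4-methoxybenzyloxy)germacra-1(10),4(15),7(11)-trien-5-ol F3. Treatment of the mixture with Ti(OiPr)4, D-(−)-diisopropyl tartrate and t-BuOOH (0.6 equiv) should epoxidise the (5R) alcohol 20 much faster (matched pair, erythro product) than F3. The fallback comes back to the route at 21; recovered F3 is re-oxidised to 19 and recycled.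

**Further compounds**

F1 | step 11 | tert-butyl{[(2E,5R,6E)-3-(1,3-dioxolan-2-ylmethyl)-10-iodo-5-(4-methoxybenzyloxy)-2,6-dimethylundeca-2,6,10-trien-1-yl]oxy}dimethylsilane | CC(C)(C)[Si](C)(C)OC/C(C)=C(/CC1OCCO1)C[C@@H](OCc1ccc(OC)cc1)/C(C)=C/CCC(I)=C
F2 | step 11 | (3E,5R,6E)-3-[1-(tert-butyldimethylsilyloxy)propan-2-ylidene]-10-iodo-5-(4-methoxybenzyloxy)-6-methylundeca-6,10-dienal | O=CC/C(=C(\C)CO[Si](C)(C)C(C)(C)C)C[C@@H](OCc1ccc(OC)cc1)/C(C)=C/CCC(I)=C
F4 | step 14 | (1(10)E,5R,9R)-5-acetoxy-12-(tert-butyldimethylsilyloxy)-9-(4-methoxybenzyloxy)germacra-1(10),4(15),7(11)-triene | C=C1CC/C=C(\C)[C@H](OCc2ccc(OC)cc2)C/C(=C(/C)CO[Si](C)(C)C(C)(C)C)C[C@H]1OC(C)=O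
F5 | step 14 | (1(10)E,4E,9R)-15-acetoxy-12-(tert-butyldimethylsilyloxy)-9-(4-methoxybenzyloxy)germacra-1(10),4,7(11)-triene | CC(=O)OC/C1=C/C/C(=C(\C)CO[Si](C)(C)C(C)(C)C)C[C@@H](OCc2ccc(OC)cc2)/C(C)=C/CC1
F6 | step 14 | (1(10)E,4E,9R)-12-(tert-butyldimethylsilyloxy)-9-(4-methoxybenzyloxy)germacra-1(10),4,7(11)-trien-15-ol | OC/C1=C/C/C(=C(\C)CO[Si](C)(C)C(C)(C)C)C[C@@H](OCc2ccc(OC)cc2)/C(C)=C/CC1
F3 | step 13 | (1(10)E,5S,9R)-12-(tert-butyldimethylsilyloxy)-9-(4-methoxybenzyloxy)germacra-1(10),4(15),7(11)-trien-5-ol | C=C1CC/C=C(\C)[C@H](OCc2ccc(OC)cc2)C/C(=C(/C)CO[Si](C)(C)C(C)(C)C)C[C@@H]1O
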